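The data were generated by integration with constants of no real substance; noise was put on by code.

Slowness is the first thing to read in these flasks, so time each one against its 6.0 h run.

| flask | free monomer | initiator | temperature | remark | time |
|---|---|---|---|---|---|
| eta | 3 M | 2.8 mol% | 24 °C | run made earlier |  |
| gamma | 3 M | 6.3 mol% | 65 °C | run made earlier |  |
| epsilon | 1.5 M | 4.2 mol% | 24 °C | run made earlier |  |
| west | 3.0 M | 4.2 mol% | 30 °C |  | 6.0 h |
| north-east | 3.0 M | 4.2 mol% | 5 °C |  | 6.0 h |
| north-west | 3.0 M | 4.2 mol% | 55 °C |  | 6.0 h |
| south | 3.0 M | 4.2 mol% | 80 °C |  | 6.0 h |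

- eta (time / h: monomer in chains / %, free monomer / %): 0.500: 1.9, 99.8; 0.667: 0.5, 100.1; 1.00: 0, 99.1; 1.50: 0, 100.8; 2.50: 0, 99.4; 4.00: 0, 102.6; 6.00: 0.1, 101.3
- gamma (time / min: monomer in chains / %, free monomer / %): 4.00: 0, 100.0; 10.0: 2.0, 97.7; 15.0: 2.6, 97.1; 25.0: 5.3, 94.5; 40.0: 8.2, 92.7; 50.0: 11.5, 90.2; 60.0: 10.3, 88.9
- epsilon (time / h: monomer in chains / %, free monomer / %): 1.33: 0, 101.0; 2.50: 0.5, 101.2; 4.00: 0.5, 99.3; 5.00: 1.2, 99.4; 6.00: 0, 99.6

(standard deviation of a reading: 1 percentage point)

- the analysis behind the earlier runs scatters by 1 percentage point, standard deviation
- reactions considered so far: free monomer + initiator -> living end + monomer in chains; free monomer + living end -> monomer in chains + living end; monomer in chains + living end -> free monomer + living end; 2 living end -> dead end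

- the best flask by amount of monomer in chains, in percent of the free monomer charged; "all alike" if 1.5 percentage points covers them all (west / north-east / north-west / south / all alike)
- amount of monomer in chains at the end, in percent of the free monomer charged, west
- amount of monomer in chains at the end, in percent of the free monomer charged, north-east
- amount of monomer in chains at the end, in percent of the free monomer charged, north-west
- amount of monomer in chains at the end, in percent of the free monomer charged, south

Start from the gamma run, whose free monomer falls to 88.9% in 60.0 min. Divide that time by the fraction lost to get 9.01 h: this is the filling time, the time a flask needs to turn its whole charge of free monomer into chains at the pace it holds. It is a reading and carries the scatter of 1 percentage point.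

Now climb down the ladder, my own reckoning. Assume pace goes with initiator: at 4.2 mol%, gamma's temperature gives a filling time of 13.5 h, longer than the run, so the yardstick for a run is 44.4%. Expect north-west, colder than gamma, below that mark. South is hotter than gamma, but gamma reached 10.3% in chains, so its readings do not show how a pace holds further on.

On the lowest rungs, eta and epsilon read 0.1% and 0% at their last times, inside the scatter, so their filling times lie far beyond a run. Expect west, warmer than eta, and north-east, colder than eta, to stay near the scatter too.

The forecast names south: west 0.8%, north-east 0%, north-west 14% (6% to 28%), south 35% (10% to 75%), with the words “South is therefore my likely best but very uncertain”.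

The flasks give south as best: west 0.813%, north-east 0.0250%, north-west 17.6%, south 41.9%.

    free monomer + initiator → living end + monomer in chains (k = 4.65 × 10⁻⁴ M⁻¹ s⁻¹, Ea = 93.0 kJ mol⁻¹)
    free monomer + living end → monomer in chains + living end, rate k2*[living end]*[free monomer] (k = 0.00147 M⁻¹ s⁻¹, Ea = 90.0 kJ mol⁻¹)
    monomer in chains + living end → free monomer + living end, rate k3*[living end] as long as [monomer in chains] is above zero (k = 7.77 × 10⁻⁴ s⁻¹, Ea = 115 kJ mol⁻¹)
    2 living end → dead end (k = 0.00376 M⁻¹ s⁻¹, Ea = 85.0 kJ mol⁻¹)
    (constants at 80 °C)

South ends 6.9 points above the forecast but below my yardstick, and its filling time is 8.37 h up to 3.00 h, when initiator stands at 0%, then 49.5 h afterwards. North-west, with initiator at 27.5% at that same time, goes from 32.1 h to 36.4 h.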